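**Abbreviations and assumption.** TBS = tert-butyldimethylsilyl, TMS = trimethylsilyl, PMB = 4-methoxybenzyl, PMP = 4-methoxyphenyl, DMP = Dess–Martin periodinane, TsDPEN = N-tosyl-1,2-diphenylethylenediamine ligand.
Assumption: the SMILES is read as the (7R,8R,10R,11R,14S)-4Z,12E,16Z,19Z isomer, with fatty-acid numbering (C1 = lactone carbonyl, C22 = terminal CH3) used throughout.

## Retrosynthetic overview

1. The eight-membered lactone is closed last (Yamaguchi) from a (4Z)-7-hydroxyhept-4-enoic acid; the 4Z olefin comes from a Wittig reaction of a C5 aldehyde with the 3-carboxypropyl ylide.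
2. C11–C12 is cut to a cyclopropanecarbaldehyde (C5–C11) and a terminal alkyne (C12–C22); the ynone is reduced by Noyori transfer hydrogenation (C11) and then by NaAlH2(OCH2CH2OMe)2 to the 12E olefin.
3. The cyclopropane is made by hydroxyl-directed Simmons–Smith reaction of an (R,E)-allylic alcohol; C7 comes from Noyori transfer hydrogenation of an achiral ynone.
4. The alkyne fragment gets C14 from a ketoreductase reduction of a TMS-ynone and the 16Z,19Z diene from a Z-selective Wittig reaction with the (Z)-hex-3-enyl ylide.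
5. Ring order: cyclopropane (step 7), temporary PMP-dioxane (step 8, opened in step 26), eight-membered lactone (step 30).

## Fragment A (C5–C11 aldehyde)

Step 1
Reactants: 1 propane-1,3-diol
Product: 2 3-(PMB-oxy)propan-1-ol
Conditions: NaH (1.0 equiv), 4-methoxybenzyl chloride (1.0 equiv), n-Bu4NI (cat.), THF/DMF, 0 °C → rt, diol in threefold excess
Reagents that add atoms: 4-methoxybenzyl chloride, COc1ccc(CCl)cc1
Why: Williamson etherification, where the excess of the symmetrical diol makes the mono-ether the main product.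

Step 2
Reactants: 2 3-(PMB-oxy)propan-1-ol
Product: 3 3-(PMB-oxy)propanal
Conditions: TEMPO (10 mol%), PhI(OAc)2, CH2Cl2, rt
Reagents that add atoms: none
Why: TEMPO/oxoammonium oxidation of a primary alcohol stops at the aldehyde and leaves the PMB ether alone.

Step 3
Reactants: 3 3-(PMB-oxy)propanal; 4 tert-butyldimethyl(prop-2-yn-1-yloxy)silane
Product: 6 racemic 6-(TBS-oxy)-1-(PMB-oxy)hex-4-yn-3-ol, via alkynyllithium 5 (not isolated)
Conditions: 4, n-BuLi, THF, −78 °C; then 3, −78 → 0 °C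
Reagents that add atoms: none
Why: 1,2-addition of a lithium acetylide to an aldehyde, giving a racemic carbinol that is erased in step 4.

Step 4
Reactants: 6 racemic 6-(TBS-oxy)-1-(PMB-oxy)hex-4-yn-3-ol
Product: 7 6-(TBS-oxy)-1-(PMB-oxy)hex-4-yn-3-one
Conditions: DMP, CH2Cl2, rt
Reagents that add atoms: none
Why: Dess–Martin oxidation of a propargylic alcohol gives the ynone without touching silyl or PMB ethers.

Step 5
Reactants: 7 6-(TBS-oxy)-1-(PMB-oxy)hex-4-yn-3-one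
Product: 8 (3R)-6-(TBS-oxy)-1-(PMB-oxy)hex-4-yn-3-ol
Conditions: Ru[(R,R)-TsDPEN](p-cymene) (2 mol%, preformed amido complex), i-PrOH, rt
Reagents that add atoms: none
Why: Noyori asymmetric transfer hydrogenation of an α,β-acetylenic ketone, in which the (R,R)-catalyst delivers hydride to the carbonyl face that places the alkynyl group against the arene ligand, setting C7 as R.

Step 6
Reactants: 8 (3R)-6-(TBS-oxy)-1-(PMB-oxy)hex-4-yn-3-ol
Product: 9 (3R,4E)-6-(TBS-oxy)-1-(PMB-oxy)hex-4-en-3-ol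
Conditions: NaAlH2(OCH2CH2OMe)2 (1.6 equiv), THF, −20 → 0 °C; then H2O
Reagents that add atoms: none
Why: alkoxide-directed trans-hydroalumination of the propargylic alcohol followed by protonolysis gives only the E-allylic alcohol and leaves C7 untouched.

Step 7
Reactants: 9 (3R,4E)-6-(TBS-oxy)-1-(PMB-oxy)hex-4-en-3-ol
Product: 10 (1R)-1-[(1R,2R)-2-(TBS-oxymethyl)cyclopropyl]-3-(PMB-oxy)propan-1-ol
Conditions: Et2Zn (5 equiv), CH2I2 (5 equiv), CH2Cl2, −10 °C → rt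
Reagents that add atoms: diiodomethane, C(I)I
Why: hydroxyl-directed Simmons–Smith (Furukawa) cyclopropanation, in which the zinc alkoxide delivers CH2 to the alkene face syn to the C7 oxygen in the conformer with C7–H eclipsing the olefin (minimal A(1,3) strain), giving the trans (8R,10R) ring stereospecifically from the E-olefin, with the minor anti isomer removed by chromatography.

Step 8
Reactants: 10 (1R)-1-[(1R,2R)-2-(TBS-oxymethyl)cyclopropyl]-3-(PMB-oxy)propan-1-ol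
Product: 11 (2R,4R)-4-[(1R,2R)-2-(TBS-oxymethyl)cyclopropyl]-2-(4-methoxyphenyl)-1,3-dioxane
Conditions: DDQ (1.2 equiv), 4 Å molecular sieves, CH2Cl2, 0 °C
Reagents that add atoms: none
Why: anhydrous DDQ oxidation of the PMB ether gives an oxocarbenium ion that the C7 hydroxyl traps as the six-membered PMP acetal with the aryl group equatorial (cis), protecting O5 and O7 together.

Step 9
Reactants: 11 (2R,4R)-4-[(1R,2R)-2-(TBS-oxymethyl)cyclopropyl]-2-(4-methoxyphenyl)-1,3-dioxane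
Product: 12 {(1R,2R)-2-[(2R,4R)-2-(4-methoxyphenyl)-1,3-dioxan-4-yl]cyclopropyl}methanol
Conditions: n-Bu4NF, THF, 0 °C → rt
Reagents that add atoms: none
Why: fluoride desilylation of the primary TBS ether, with the acetal inert to fluoride.

Step 10
Reactants: 12 {(1R,2R)-2-[(2R,4R)-2-(4-methoxyphenyl)-1,3-dioxan-4-yl]cyclopropyl}methanol
Product: 13 (1R,2R)-2-[(2R,4R)-2-(4-methoxyphenyl)-1,3-dioxan-4-yl]cyclopropane-1-carbaldehyde
Conditions: DMP, NaHCO3, CH2Cl2, 0 °C → rt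
Reagents that add atoms: none
Why: buffered Dess–Martin oxidation gives the trans-cyclopropanecarbaldehyde, which is configurationally stable, without acetal loss.

## Fragment B (C12–C22 alkyne)

Step 11
Reactants: 3 3-(PMB-oxy)propanal; 14 ethynyltrimethylsilane
Product: 16 racemic 5-(PMB-oxy)-1-(TMS)pent-1-yn-3-ol, via lithium trimethylsilylacetylide 15 (not isolated)
Conditions: 14, n-BuLi, THF, −78 °C; then 3, −78 → 0 °C
Reagents that add atoms: none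
Why: acetylide 1,2-addition to the aldehyde, giving a racemic carbinol that is erased in step 12.

Step 12
Reactants: 16 racemic 5-(PMB-oxy)-1-(TMS)pent-1-yn-3-ol
Product: 17 5-(PMB-oxy)-1-(TMS)pent-1-yn-3-one
Conditions: DMP, CH2Cl2, rt
Reagents that add atoms: none
Why: Dess–Martin oxidation of the propargylic alcohol to the ynone.

Step 13
Reactants: 17 5-(PMB-oxy)-1-(TMS)pent-1-yn-3-one
Product: 18 (3S)-5-(PMB-oxy)-1-(TMS)pent-1-yn-3-ol
Conditions: (S)-selective NADPH-dependent ketoreductase (picked from a commercial panel), NADP+ (cat.), i-PrOH (10% v/v), KH2PO4/K2HPO4 buffer pH 7, 30 °C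
Reagents that add atoms: none
Why: enzymatic asymmetric ketone reduction, in which the ketoreductase transfers hydride from NADPH (recycled by i-PrOH) to a single face of the activated ynone held in its active site, setting C14 as S in >99% ee.

Step 14
Reactants: 18 (3S)-5-(PMB-oxy)-1-(TMS)pent-1-yn-3-ol
Product: 19 (3S)-3-(TBS-oxy)-5-(PMB-oxy)-1-(TMS)pent-1-yne
Conditions: TBSCl, imidazole, DMF, rt
Reagents that add atoms: tert-butyldimethylsilyl chloride, CC(C)(C)[Si](C)(C)Cl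
Why: imidazole-promoted silylation of the secondary alcohol.

Step 15
Reactants: 19 (3S)-3-(TBS-oxy)-5-(PMB-oxy)-1-(TMS)pent-1-yne
Product: 20 (3S)-3-(TBS-oxy)-5-(TMS)pent-4-yn-1-ol
Conditions: DDQ, CH2Cl2/pH 7 buffer (10:1), 0 °C
Reagents that add atoms: none
Why: oxidative PMB cleavage by DDQ, to which the TBS ether and silyl alkyne are inert.

Step 16
Reactants: 20 (3S)-3-(TBS-oxy)-5-(TMS)pent-4-yn-1-ol
Product: 21 (3S)-3-(TBS-oxy)-5-(TMS)pent-4-ynal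
Conditions: DMP, NaHCO3, CH2Cl2, 0 °C → rt; used at once
Reagents that add atoms: none
Why: buffered Dess–Martin oxidation gives the β-silyloxy aldehyde under neutral conditions that avoid β-elimination.

Step 17
Reactants: 22 (Z)-hex-3-en-1-ol
Product: 23 (Z)-1-iodohex-3-ene
Conditions: PPh3, iodine, imidazole, CH2Cl2, 0 °C → rt
Reagents that add atoms: iodine, [I][I]
Why: Appel iodination of a primary alcohol, which leaves the Z-olefin untouched.

Step 18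
Reactants: 23 (Z)-1-iodohex-3-ene
Product: 24 [(Z)-hex-3-en-1-yl]triphenylphosphonium iodide
Conditions: PPh3, MeCN, 80 °C
Reagents that add atoms: triphenylphosphine, c1ccc(cc1)P(c1ccccc1)c1ccccc1
Why: SN2 quaternisation of triphenylphosphine by a primary iodide.

Step 19
Reactants: 21 (3S)-3-(TBS-oxy)-5-(TMS)pent-4-ynal; 24 [(Z)-hex-3-en-1-yl]triphenylphosphonium iodide
Product: 26 (3S,5Z,8Z)-3-(TBS-oxy)-1-(TMS)undeca-5,8-dien-1-yne, via phosphorus ylide 25 (not isolated)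
Conditions: 24, NaN(SiMe3)2, THF, −78 → 0 °C; then 21, −78 °C → rt
Reagents that add atoms: none
Why: Wittig olefination with a non-stabilised ylide under lithium-free conditions goes through the kinetic cis-oxaphosphetane to the new Z-olefin (C16=C17), and the low temperature suppresses β-elimination of the silyloxy group.

Step 20
Reactants: 26 (3S,5Z,8Z)-3-(TBS-oxy)-1-(TMS)undeca-5,8-dien-1-yne
Product: 27 (3S,5Z,8Z)-3-(TBS-oxy)undeca-5,8-dien-1-yne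
Conditions: K2CO3 (cat.), MeOH, rt
Reagents that add atoms: none
Why: base-catalysed methanolysis of the alkynyl C–Si bond, which leaves the O–TBS ether intact.

## Coupling and endgame

Step 21
Reactants: 27 (3S,5Z,8Z)-3-(TBS-oxy)undeca-5,8-dien-1-yne; 13 (1R,2R)-2-[(2R,4R)-2-(4-methoxyphenyl)-1,3-dioxan-4-yl]cyclopropane-1-carbaldehyde
Product: 29 (1RS,4S,6Z,9Z)-4-(TBS-oxy)-1-{(1R,2R)-2-[(2R,4R)-2-(4-methoxyphenyl)-1,3-dioxan-4-yl]cyclopropyl}dodeca-6,9-dien-2-yn-1-ol, via alkynyllithium 28 (not isolated)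
Conditions: 27, n-BuLi, THF, −78 °C; then 13, −78 °C
Reagents that add atoms: none
Why: acetylide addition to the aldehyde forms the C11–C12 bond, and the C11 epimer mixture is of no consequence because step 22 oxidises it.

Step 22
Reactants: 29 propargylic alcohol (C11 epimers)
Product: 30 (4S,6Z,9Z)-4-(TBS-oxy)-1-{(1R,2R)-2-[(2R,4R)-2-(4-methoxyphenyl)-1,3-dioxan-4-yl]cyclopropyl}dodeca-6,9-dien-2-yn-1-one
Conditions: DMP, NaHCO3, CH2Cl2, 0 °C → rt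
Reagents that add atoms: none
Why: buffered Dess–Martin oxidation converges both epimers to one cyclopropyl ynone.

Step 23
Reactants: 30 cyclopropyl ynone
Product: 31 (1S,4S,6Z,9Z)-4-(TBS-oxy)-1-{(1R,2R)-2-[(2R,4R)-2-(4-methoxyphenyl)-1,3-dioxan-4-yl]cyclopropyl}dodeca-6,9-dien-2-yn-1-ol
Conditions: Ru[(S,S)-TsDPEN](p-cymene) (3 mol%, preformed amido complex), i-PrOH, rt
Reagents that add atoms: none
Why: Noyori asymmetric transfer hydrogenation of the ynone is catalyst-controlled, so the (S,S)-catalyst sets C11 as S at the alkyne stage, which becomes 11R by the CIP rules once the alkyne is an alkene.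

Step 24
Reactants: 31 (1S)-propargylic alcohol
Product: 32 (1R,2E,4S,6Z,9Z)-4-(TBS-oxy)-1-{(1R,2R)-2-[(2R,4R)-2-(4-methoxyphenyl)-1,3-dioxan-4-yl]cyclopropyl}dodeca-2,6,9-trien-1-ol
Conditions: NaAlH2(OCH2CH2OMe)2 (2 equiv), THF, −20 → 0 °C; then H2O
Reagents that add atoms: none
Why: trans-hydroalumination directed by the C11 alkoxide gives only the 12E olefin, while the isolated Z-olefins, the acetal and the silyl ether do not react.

Step 25
Reactants: 32 (E)-allylic alcohol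
Product: 33 (2R,4R)-4-{(1R,2R)-2-[(1R,2E,4S,6Z,9Z)-1,4-bis(TBS-oxy)dodeca-2,6,9-trien-1-yl]cyclopropyl}-2-(4-methoxyphenyl)-1,3-dioxane
Conditions: TBSCl, imidazole, DMAP (cat.), DMF, rt → 40 °C
Reagents that add atoms: tert-butyldimethylsilyl chloride, CC(C)(C)[Si](C)(C)Cl
Why: silylation under basic conditions protects C11-OH and does not endanger the PMP acetal.

Step 26
Reactants: 33 bis-TBS PMP acetal
Product: 34 (3R)-3-{(1R,2R)-2-[(1R,2E,4S,6Z,9Z)-1,4-bis(TBS-oxy)dodeca-2,6,9-trien-1-yl]cyclopropyl}-3-(PMB-oxy)propan-1-ol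
Conditions: i-Bu2AlH (4 equiv), CH2Cl2, −78 → 0 °C; then H2O
Reagents that add atoms: none
Why: reductive opening of the PMP acetal, where aluminium binds the less hindered O5 and hydride reduces the resulting oxocarbenium ion, leaving PMB on O7 and a free primary C5 alcohol.

Step 27
Reactants: 34 primary alcohol
Product: 35 (3R)-3-{(1R,2R)-2-[(1R,2E,4S,6Z,9Z)-1,4-bis(TBS-oxy)dodeca-2,6,9-trien-1-yl]cyclopropyl}-3-(PMB-oxy)propanal
Conditions: DMP, NaHCO3, CH2Cl2, 0 °C → rt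
Reagents that add atoms: none
Why: buffered Dess–Martin oxidation to the β-alkoxy aldehyde without olefin or silyl ether damage.

Step 28
Reactants: 35 C5 aldehyde; 36 (3-carboxypropyl)triphenylphosphonium bromide
Product: 38 (4Z,7R)-7-{(1R,2R)-2-[(1R,2E,4S,6Z,9Z)-1,4-bis(TBS-oxy)dodeca-2,6,9-trien-1-yl]cyclopropyl}-7-(PMB-oxy)hept-4-enoic acid, via ylide carboxylate 37 (not isolated)
Conditions: 36, NaN(SiMe3)2 (2 equiv per 36), THF, 0 °C; then 35, −78 °C → rt; then 1 M HCl to pH 4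
Reagents that add atoms: none
Why: Z-selective Wittig olefination with the non-stabilised carboxy ylide installs C1–C4 and the 4Z olefin in one operation.

Step 29
Reactants: 38 PMB-protected acid
Product: 39 (4Z,7R)-7-{(1R,2R)-2-[(1R,2E,4S,6Z,9Z)-1,4-bis(TBS-oxy)dodeca-2,6,9-trien-1-yl]cyclopropyl}-7-hydroxyhept-4-enoic acid
Conditions: DDQ (1.5 equiv), CH2Cl2/pH 7 buffer (10:1), 0 °C
Reagents that add atoms: none
Why: oxidative PMB cleavage by DDQ attacks only the electron-rich benzyl ether and frees C7-OH alone, while silyl ethers and isolated olefins are left alone at 0 °C.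

Step 30
Reactants: 39 seco acid
Product: 41 (5Z,8R)-8-{(1R,2R)-2-[(1R,2E,4S,6Z,9Z)-1,4-bis(TBS-oxy)dodeca-2,6,9-trien-1-yl]cyclopropyl}-3,4,7,8-tetrahydro-2H-oxocin-2-one, via mixed anhydride 40 (not isolated)
Conditions: 2,4,6-trichlorobenzoyl chloride, Et3N, THF, rt; then slow addition to DMAP, toluene, 80 °C (final 1 mM)
Reagents that add atoms: none
Why: Yamaguchi lactonisation, in which the Z-olefin pre-organises the chain for eight-membered ring closure at high dilution and acyl–oxygen bond formation retains the C7 configuration.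

Step 31
Reactants: 41 bis-TBS lactone
Product: 42 (5Z,8R)-8-{(1R,2R)-2-[(1R,2E,4S,6Z,9Z)-1,4-dihydroxydodeca-2,6,9-trien-1-yl]cyclopropyl}-3,4,7,8-tetrahydro-2H-oxocin-2-one (target)
Conditions: HF·pyridine, pyridine, THF, 0 °C → rt
Reagents that add atoms: none
Why: buffered fluoride desilylation removes both TBS ethers without opening the lactone or ionising the allylic/cyclopropylcarbinyl alcohol.

## Compound list

1 | propane-1,3-diol | OCCCO | starting material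
2 | 3-(PMB-oxy)propan-1-ol | COc1ccc(COCCCO)cc1 | intermediate
3 | 3-(PMB-oxy)propanal | COc1ccc(COCCC=O)cc1 | intermediate
4 | tert-butyldimethyl(prop-2-yn-1-yloxy)silane | C#CCO[Si](C)(C)C(C)(C)C | starting material
5 | [3-(TBS-oxy)prop-1-yn-1-yl]lithium | [Li]C#CCO[Si](C)(C)C(C)(C)C | intermediate
6 | racemic 6-(TBS-oxy)-1-(PMB-oxy)hex-4-yn-3-ol | COc1ccc(COCCC(O)C#CCO[Si](C)(C)C(C)(C)C)cc1 | intermediate
7 | 6-(TBS-oxy)-1-(PMB-oxy)hex-4-yn-3-one | COc1ccc(COCCC(=O)C#CCO[Si](C)(C)C(C)(C)C)cc1 | intermediate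
8 | (3R)-6-(TBS-oxy)-1-(PMB-oxy)hex-4-yn-3-ol | CC(C)(C)[Si](C)(C)OCC#C[C@H](O)CCOCc1ccc(OC)cc1 | intermediate
9 | (3R,4E)-6-(TBS-oxy)-1-(PMB-oxy)hex-4-en-3-ol | CC(C)(C)[Si](C)(C)OC/C=C/[C@H](O)CCOCc1ccc(OC)cc1 | intermediate
10 | (1R)-1-[(1R,2R)-2-(TBS-oxymethyl)cyclopropyl]-3-(PMB-oxy)propan-1-ol | CC(C)(C)[Si](C)(C)OC[C@@H]1C[C@H]1[C@H](O)CCOCc2ccc(OC)cc2 | intermediate
11 | (2R,4R)-4-[(1R,2R)-2-(TBS-oxymethyl)cyclopropyl]-2-(4-methoxyphenyl)-1,3-dioxane | CC(C)(C)[Si](C)(C)OC[C@@H]1C[C@H]1[C@H]1CCO[C@@H](c2ccc(OC)cc2)O1 | intermediate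
12 | {(1R,2R)-2-[(2R,4R)-2-(4-methoxyphenyl)-1,3-dioxan-4-yl]cyclopropyl}methanol | OC[C@@H]1C[C@H]1[C@H]1CCO[C@@H](c2ccc(OC)cc2)O1 | intermediate
13 | (1R,2R)-2-[(2R,4R)-2-(4-methoxyphenyl)-1,3-dioxan-4-yl]cyclopropane-1-carbaldehyde | O=C[C@@H]1C[C@H]1[C@H]1CCO[C@@H](c2ccc(OC)cc2)O1 | intermediate
14 | ethynyltrimethylsilane | C#C[Si](C)(C)C | starting material
15 | [(trimethylsilyl)ethynyl]lithium | [Li]C#C[Si](C)(C)C | intermediate
16 | racemic 5-(PMB-oxy)-1-(TMS)pent-1-yn-3-ol | COc1ccc(COCCC(O)C#C[Si](C)(C)C)cc1 | intermediate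
17 | 5-(PMB-oxy)-1-(TMS)pent-1-yn-3-one | COc1ccc(COCCC(=O)C#C[Si](C)(C)C)cc1 | intermediate
18 | (3S)-5-(PMB-oxy)-1-(TMS)pent-1-yn-3-ol | COc1ccc(COCC[C@H](O)C#C[Si](C)(C)C)cc1 | intermediate
19 | (3S)-3-(TBS-oxy)-5-(PMB-oxy)-1-(TMS)pent-1-yne | COc1ccc(COCC[C@H](O[Si](C)(C)C(C)(C)C)C#C[Si](C)(C)C)cc1 | intermediate
20 | (3S)-3-(TBS-oxy)-5-(TMS)pent-4-yn-1-ol | OCC[C@H](O[Si](C)(C)C(C)(C)C)C#C[Si](C)(C)C | intermediate
21 | (3S)-3-(TBS-oxy)-5-(TMS)pent-4-ynal | O=CC[C@H](O[Si](C)(C)C(C)(C)C)C#C[Si](C)(C)C | intermediate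
22 | (Z)-hex-3-en-1-ol | CC/C=C\CCO | starting material
23 | (Z)-1-iodohex-3-ene | CC/C=C\CCI | intermediate
24 | [(Z)-hex-3-en-1-yl]triphenylphosphonium iodide | CC/C=C\CC[P+](c1ccccc1)(c1ccccc1)c1ccccc1.[I-] | intermediate
25 | [(Z)-hex-3-en-1-ylidene]triphenylphosphorane | CC/C=C\CC=P(c1ccccc1)(c1ccccc1)c1ccccc1 | intermediate
26 | (3S,5Z,8Z)-3-(TBS-oxy)-1-(TMS)undeca-5,8-dien-1-yne | CC/C=C\C/C=C\C[C@H](O[Si](C)(C)C(C)(C)C)C#C[Si](C)(C)C | intermediate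
27 | (3S,5Z,8Z)-3-(TBS-oxy)undeca-5,8-dien-1-yne | CC/C=C\C/C=C\C[C@H](O[Si](C)(C)C(C)(C)C)C#C | intermediate
28 | [(3S,5Z,8Z)-3-(TBS-oxy)undeca-5,8-dien-1-yn-1-yl]lithium | CC/C=C\C/C=C\C[C@H](O[Si](C)(C)C(C)(C)C)C#C[Li] | intermediate
29 | (1RS,4S,6Z,9Z)-4-(TBS-oxy)-1-{(1R,2R)-2-[(2R,4R)-2-(4-methoxyphenyl)-1,3-dioxan-4-yl]cyclopropyl}dodeca-6,9-dien-2-yn-1-ol | CC/C=C\C/C=C\C[C@H](O[Si](C)(C)C(C)(C)C)C#CC(O)[C@@H]1C[C@H]1[C@H]1CCO[C@@H](c2ccc(OC)cc2)O1 | intermediate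
30 | (4S,6Z,9Z)-4-(TBS-oxy)-1-{(1R,2R)-2-[(2R,4R)-2-(4-methoxyphenyl)-1,3-dioxan-4-yl]cyclopropyl}dodeca-6,9-dien-2-yn-1-one | CC/C=C\C/C=C\C[C@H](O[Si](C)(C)C(C)(C)C)C#CC(=O)[C@@H]1C[C@H]1[C@H]1CCO[C@@H](c2ccc(OC)cc2)O1 | intermediate
31 | (1S,4S,6Z,9Z)-4-(TBS-oxy)-1-{(1R,2R)-2-[(2R,4R)-2-(4-methoxyphenyl)-1,3-dioxan-4-yl]cyclopropyl}dodeca-6,9-dien-2-yn-1-ol | CC/C=C\C/C=C\C[C@H](O[Si](C)(C)C(C)(C)C)C#C[C@@H](O)[C@@H]1C[C@H]1[C@H]1CCO[C@@H](c2ccc(OC)cc2)O1 | intermediate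
32 | (1R,2E,4S,6Z,9Z)-4-(TBS-oxy)-1-{(1R,2R)-2-[(2R,4R)-2-(4-methoxyphenyl)-1,3-dioxan-4-yl]cyclopropyl}dodeca-2,6,9-trien-1-ol | CC/C=C\C/C=C\C[C@H](O[Si](C)(C)C(C)(C)C)/C=C/[C@@H](O)[C@@H]1C[C@H]1[C@H]1CCO[C@@H](c2ccc(OC)cc2)O1 | intermediate
33 | (2R,4R)-4-{(1R,2R)-2-[(1R,2E,4S,6Z,9Z)-1,4-bis(TBS-oxy)dodeca-2,6,9-trien-1-yl]cyclopropyl}-2-(4-methoxyphenyl)-1,3-dioxane | CC/C=C\C/C=C\C[C@H](O[Si](C)(C)C(C)(C)C)/C=C/[C@@H](O[Si](C)(C)C(C)(C)C)[C@@H]1C[C@H]1[C@H]1CCO[C@@H](c2ccc(OC)cc2)O1 | intermediate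
34 | (3R)-3-{(1R,2R)-2-[(1R,2E,4S,6Z,9Z)-1,4-bis(TBS-oxy)dodeca-2,6,9-trien-1-yl]cyclopropyl}-3-(PMB-oxy)propan-1-ol | CC/C=C\C/C=C\C[C@H](O[Si](C)(C)C(C)(C)C)/C=C/[C@@H](O[Si](C)(C)C(C)(C)C)[C@@H]1C[C@H]1[C@H](OCc1ccc(OC)cc1)CCO | intermediate
35 | (3R)-3-{(1R,2R)-2-[(1R,2E,4S,6Z,9Z)-1,4-bis(TBS-oxy)dodeca-2,6,9-trien-1-yl]cyclopropyl}-3-(PMB-oxy)propanal | CC/C=C\C/C=C\C[C@H](O[Si](C)(C)C(C)(C)C)/C=C/[C@@H](O[Si](C)(C)C(C)(C)C)[C@@H]1C[C@H]1[C@H](OCc1ccc(OC)cc1)CC=O | intermediate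
36 | (3-carboxypropyl)triphenylphosphonium bromide | OC(=O)CCC[P+](c1ccccc1)(c1ccccc1)c1ccccc1.[Br-] | starting material
37 | sodium 4-(triphenylphosphoranylidene)butanoate | [Na+].[O-]C(=O)CCC=P(c1ccccc1)(c1ccccc1)c1ccccc1 | intermediate
38 | (4Z,7R)-7-{(1R,2R)-2-[(1R,2E,4S,6Z,9Z)-1,4-bis(TBS-oxy)dodeca-2,6,9-trien-1-yl]cyclopropyl}-7-(PMB-oxy)hept-4-enoic acid | CC/C=C\C/C=C\C[C@H](O[Si](C)(C)C(C)(C)C)/C=C/[C@@H](O[Si](C)(C)C(C)(C)C)[C@@H]1C[C@H]1[C@H](OCc1ccc(OC)cc1)C/C=C\CCC(=O)O | intermediate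
39 | (4Z,7R)-7-{(1R,2R)-2-[(1R,2E,4S,6Z,9Z)-1,4-bis(TBS-oxy)dodeca-2,6,9-trien-1-yl]cyclopropyl}-7-hydroxyhept-4-enoic acid | CC/C=C\C/C=C\C[C@H](O[Si](C)(C)C(C)(C)C)/C=C/[C@@H](O[Si](C)(C)C(C)(C)C)[C@@H]1C[C@H]1[C@H](O)C/C=C\CCC(=O)O | intermediate
40 | mixed anhydride of 39 and 2,4,6-trichlorobenzoic acid | CC/C=C\C/C=C\C[C@H](O[Si](C)(C)C(C)(C)C)/C=C/[C@@H](O[Si](C)(C)C(C)(C)C)[C@@H]1C[C@H]1[C@H](O)C/C=C\CCC(=O)OC(=O)c1c(Cl)cc(Cl)cc1Cl | intermediate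
41 | (5Z,8R)-8-{(1R,2R)-2-[(1R,2E,4S,6Z,9Z)-1,4-bis(TBS-oxy)dodeca-2,6,9-trien-1-yl]cyclopropyl}-3,4,7,8-tetrahydro-2H-oxocin-2-one | CC/C=C\C/C=C\C[C@H](O[Si](C)(C)C(C)(C)C)/C=C/[C@@H](O[Si](C)(C)C(C)(C)C)[C@@H]1C[C@H]1[C@H]1C/C=C\CCC(=O)O1 | intermediate
42 | (5Z,8R)-8-{(1R,2R)-2-[(1R,2E,4S,6Z,9Z)-1,4-dihydroxydodeca-2,6,9-trien-1-yl]cyclopropyl}-3,4,7,8-tetrahydro-2H-oxocin-2-one | CC/C=C\C/C=C\C[C@H](O)/C=C/[C@@H](O)[C@@H]1C[C@H]1[C@H]1C/C=C\CCC(=O)O1 | target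

## Step count and risk

Total steps: 31. Longest linear sequence: 21 steps (steps 1–10, then 21–31; the fragment B line through steps 1, 2, 11–16, 19, 20 is equally long).

**Step 7 (directed cyclopropanation).** The syn:anti ratio for E-allylic alcohols under substrate control can be modest. The fallback uses reagent control and sets out from 9. Anhydrous DDQ with molecular sieves closes the PMB ether onto the C7 hydroxyl to give the alkenyl PMP acetal F1. n-Bu4NF then frees the primary allylic alcohol F2. Charette cyclopropanation of F2 with Zn(CH2I)2 and the stoichiometric (4S,5S)-2-butyl-N,N,N',N'-tetramethyl-1,3,2-dioxaborolane-4,5-dicarboxamide in CH2Cl2 at 0 °C gives the cyclopropylmethanol 12, where the route resumes at step 10.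

**Step 29 (DDQ on a polyene acid).** Bis-allylic or allylic oxidation may compete with PMB removal. The fallback avoids the late PMB ether and sets out from 33. Transacetalisation with pyridinium p-toluenesulfonate in MeOH at 0 °C → rt gives the 1,3-diol F3. TEMPO/PhI(OAc)2 oxidises only the primary hydroxyl to the β-hydroxy aldehyde F4. Wittig reaction of F4 with an extra equivalent of ylide 37 (the first equivalent deprotonates C7-OH) and acidification gives seco acid 39 directly, where the route resumes at step 30.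

**Step 30 (eight-membered lactonisation).** Dimer and oligomer formation may dominate. The fallback builds the ring by Claisen ring expansion and sets out from 35. CH2=CHMgBr in THF at −78 °C gives the allylic alcohol F5 (both C5 epimers usable, since C5 becomes sp2). DDQ removes the PMB ether to give the 1,3-diol F6. Acetal exchange with PhSeCH2CH(OEt)2 (pyridinium p-toluenesulfonate, toluene, 110 °C) gives the selenoacetal F7. NaIO4 oxidises it to the selenoxide F8. Heating with DBU in xylene at 140 °C eliminates PhSeOH to the ketene acetal F9, which undergoes [3,3] rearrangement in the same pot to the (Z)-lactone 41, where the route resumes at step 31.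

## Further compounds

F1 | step 7 | (2R,4R)-4-[(E)-3-(TBS-oxy)prop-1-en-1-yl]-2-(4-methoxyphenyl)-1,3-dioxane | CC(C)(C)[Si](C)(C)OC/C=C/[C@H]1CCO[C@@H](c2ccc(OC)cc2)O1
F2 | step 7 | (2E)-3-[(2R,4R)-2-(4-methoxyphenyl)-1,3-dioxan-4-yl]prop-2-en-1-ol | OC/C=C/[C@H]1CCO[C@@H](c2ccc(OC)cc2)O1
F3 | step 29 | (1R)-1-{(1R,2R)-2-[(1R,2E,4S,6Z,9Z)-1,4-bis(TBS-oxy)dodeca-2,6,9-trien-1-yl]cyclopropyl}propane-1,3-diol | CC/C=C\C/C=C\C[C@H](O[Si](C)(C)C(C)(C)C)/C=C/[C@@H](O[Si](C)(C)C(C)(C)C)[C@@H]1C[C@H]1[C@H](O)CCO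
F4 | step 29 | (3R)-3-{(1R,2R)-2-[(1R,2E,4S,6Z,9Z)-1,4-bis(TBS-oxy)dodeca-2,6,9-trien-1-yl]cyclopropyl}-3-hydroxypropanal | CC/C=C\C/C=C\C[C@H](O[Si](C)(C)C(C)(C)C)/C=C/[C@@H](O[Si](C)(C)C(C)(C)C)[C@@H]1C[C@H]1[C@H](O)CC=O
F5 | step 30 | (3RS,5R)-5-{(1R,2R)-2-[(1R,2E,4S,6Z,9Z)-1,4-bis(TBS-oxy)dodeca-2,6,9-trien-1-yl]cyclopropyl}-5-(PMB-oxy)pent-1-en-3-ol | CC/C=C\C/C=C\C[C@H](O[Si](C)(C)C(C)(C)C)/C=C/[C@@H](O[Si](C)(C)C(C)(C)C)[C@@H]1C[C@H]1[C@H](OCc1ccc(OC)cc1)CC(O)C=C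
F6 | step 30 | (1R,3RS)-1-{(1R,2R)-2-[(1R,2E,4S,6Z,9Z)-1,4-bis(TBS-oxy)dodeca-2,6,9-trien-1-yl]cyclopropyl}pent-4-ene-1,3-diol | CC/C=C\C/C=C\C[C@H](O[Si](C)(C)C(C)(C)C)/C=C/[C@@H](O[Si](C)(C)C(C)(C)C)[C@@H]1C[C@H]1[C@H](O)CC(O)C=C
F7 | step 30 | (4R)-4-{(1R,2R)-2-[(1R,2E,4S,6Z,9Z)-1,4-bis(TBS-oxy)dodeca-2,6,9-trien-1-yl]cyclopropyl}-2-[(phenylselanyl)methyl]-6-vinyl-1,3-dioxane (epimers at C2 and C6) | CC/C=C\C/C=C\C[C@H](O[Si](C)(C)C(C)(C)C)/C=C/[C@@H](O[Si](C)(C)C(C)(C)C)[C@@H]1C[C@H]1[C@H]1CC(C=C)OC(C[Se]c2ccccc2)O1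
F8 | step 30 | (4R)-4-{(1R,2R)-2-[(1R,2E,4S,6Z,9Z)-1,4-bis(TBS-oxy)dodeca-2,6,9-trien-1-yl]cyclopropyl}-2-[(phenylseleninyl)methyl]-6-vinyl-1,3-dioxane | CC/C=C\C/C=C\C[C@H](O[Si](C)(C)C(C)(C)C)/C=C/[C@@H](O[Si](C)(C)C(C)(C)C)[C@@H]1C[C@H]1[C@H]1CC(C=C)OC(C[Se](=O)c2ccccc2)O1
F9 | step 30 | (4R)-4-{(1R,2R)-2-[(1R,2E,4S,6Z,9Z)-1,4-bis(TBS-oxy)dodeca-2,6,9-trien-1-yl]cyclopropyl}-2-methylidene-6-vinyl-1,3-dioxane | CC/C=C\C/C=C\C[C@H](O[Si](C)(C)C(C)(C)C)/C=C/[C@@H](O[Si](C)(C)C(C)(C)C)[C@@H]1C[C@H]1[C@H]1CC(C=C)OC(=C)O1
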